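## Structural features

The target is a 2,3,4,6-tetrasubstituted oxane of configuration 2S,3S,4S,6S: O1; C2 bears a 4-hydroxyphenyl group (ring B); C3 a hydroxyl; C4 ring A; C5 is a methylene; C6 bears a 2-(4-hydroxyphenyl)ethyl chain (ring C). Ring A is a 2,4-dihydroxy-6-methoxyphenyl ketone bonded through C3′ to C4 and carrying at C1′ an (E)-4-hydroxycinnamoyl unit (ring D), that is, a 2′-hydroxychalcone. C2, C3 and C4 are contiguous: the C2 aryl is cis to the C3 hydroxyl, the hydroxyl is trans to ring A, ring A is cis to the C6 chain, and C2/C6 are trans. In the chair that keeps C3, C4 and C6 equatorial the C2 aryl is therefore axial. This is the less stable C2 epimer: the C2–O1 bond is a 4-hydroxybenzyl ether, and acid would ionise it and let it reclose to the all-equatorial isomer. The 2′-hydroxychalcone closes to a flavanone in aqueous base or strong acid and its C=C does not survive hydrogenation, so the five phenols must be unmasked under near-neutral conditions and every reduction must precede the enone. The real difficulties are the kinetic 2,6-trans relationship, the hindered C4–aryl bond flanked by two ring A oxygens, and the relative configuration of C2/C3/C4. The key step uses the fact that O1–C2(aryl) plus the oxygenated run C3–C6 is a furan-2-yl aryl carbinol in disguise: furan C2–C5 become C3–C6 and the carbinol oxygen becomes O1.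

## Logic of the disconnections

29 from 28. The three aryl O–Si bonds are cut last. Fluoride buffered with acetic acid is neither acidic (C2–O1 ionisation) nor basic (flavanone closure). A methoxymethyl ether on ring B would need acid at the end, so rings B, C and D carry triisopropylsilyl ethers throughout. The demand is that these ethers outlive every earlier step.

28 from 26. The two O–CH2 acetal bonds on ring A are cut. They are needed as lithiation directors up to 26 and are exchanged for labile silyl ethers (27) by a silyl triflate/bipyridyl reagent instead of mineral acid. The exchange must spare aryl silyl ethers, the enone and the benzylic ether.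

26 from 24 and 6. The C1′–C(=O) bond is cut. The enone cannot be present during hydrogenation, so the whole cinnamoyl unit arrives after the reductions. An anionic acylation (through 25) avoids the Lewis acids of a Friedel–Crafts route. In 24 the two ring A carbons next to the methoxy group are equivalent, so there is no regiochemical question. The demand is site-selective lithiation beside a free hydroxyl and 1,2-addition to the amide.

24 from 23. The C4–H and C5–H bonds are cut. A C4=C5 alkene lets the C3 hydroxyl deliver hydrogen to its own face and so fix C4. The demand is a hydroxyl cis to the C2 aryl and a catalyst that reduces a hindered trisubstituted alkene.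

23 from 22. The four C–H bonds of the side-chain CH2CH2 are cut. The chain is best introduced as a linear sp-carbon nucleophile. The demand is alkyne saturation without touching the ring alkene or the benzylic and allylic C–O bonds.

22 from 19 and 8. The C4–C(ring A) bond is cut as an sp2–sp2 coupling of a vinyl bromide with an arylzinc (through 20 and 21). Ring A becomes a two-step symmetric fragment. The coupling is placed after the ketone reduction so that C2 is no longer α to a carbonyl group when organometallics are present.

19 from 17. The C3–O bond is cut with inversion (through 18). Hydride reduction gives the hydroxyl trans to the C2 aryl, while the target and the directed hydrogenation need it cis. The demand is a clean SN2 displacement at a hindered allylic carbon.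

17 from 16. The C3–H bond is cut (1,2-reduction of the enone).

16 from 15 and 4. The C6–C(sp) bond is cut. C6 is an acetal carbon and therefore a natural electrophile. The cut removes the C6 stereocentre and the ring C chain. The demand is addition trans to the C2 aryl.

15 from 14. The acetyl C–O bond is cut (anomeric activation).

14 from 12 (key). The O1–C6 bond is cut and C3–C6 are folded back into a furan (through 13). The ring, the C3 ketone, the C4 handle and the C6 acetal all come from one aromatic ring and a single stereocentre. The anomeric centre of 14 is stereogenic but labile. The demand is furan-selective oxidation. The furan carries bromine at its C3 so that the rearrangement delivers the C4 halide directly and no base-mediated α-iodination is needed on a C2-epimerisable enone.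

12 from 2 and 9. The carbinol carbon–ring B bond is cut as a catalytic enantioselective aryl transfer (through 10 and 11). Reducing the corresponding ketone would require a catalyst to tell a furyl from a phenyl ring; the aryl transfer only has to tell the two faces of an aldehyde, and it is shorter.

6 from 2 and 5; 4 from 2 and 3; 2 from 1; 8 from 7. These cut an aryl–vinyl bond, an aryl–alkynyl bond, an O–Si bond and two O–CH2 bonds. One protected bromophenol serves rings B, C and D.

## Other disconnections considered

Alternative 1: The cut is C5–C6 and O1–C2 (hetero-Diels–Alder), followed by the C2–aryl bond. In the forward sense the aldehyde carrying ring C and a 1-alkoxy-2,3-bis(silyloxy) diene combine under a chiral Lewis acid to give dihydropyranone A1. Its locants need correcting: in target numbering it is a 5,6-dihydro-4H-pyran-4-one with the silyloxy group on C3 and the chain on C6; "2,3-dihydro" belongs to the ring's own numbering, in which the chain carbon is C2. An aryl cuprate then adds axially at the enol ether carbon to give the 2,6-trans ring.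
- In its favour: C6 is set by a catalyst with the saturated chain already in place, so no alkyne and no step 12. The C3 oxygen is built in and, being α to the C4 ketone, can settle equatorial, so no inversion is needed. On these points it is better than the chosen plan.
- Equal: both plans obtain 2,6-trans by axial attack on a ring electrophile.
- Against: C4 is a ketone carbon. Ring A would have to add as a di-ortho-substituted nucleophile to a hindered, enolisable α-silyloxy ketone and the tertiary alcohol then be removed with control of C4. While the C4 ketone is present the 2,6-trans oxanone can open by retro-oxa-Michael reaction and reclose cis.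
- Step economy: comparable up to A1, longer after it. The chosen plan forms the C4–aryl bond by coupling at a carbon that carries its halogen from the first step.

Alternative 2: The cut is C1′–C2′ of ring A. In the forward sense a Claisen-type closure of an open-chain masked triketo ester attached to C4 gives A2 after enolisation.
- In its favour: the substitution pattern of ring A is written into the chain, so there is no hindered aryl coupling and no late metalation, and the cinnamoyl unit arrives with the chain. After A2 only deprotection remains, which is better than the chosen endgame (steps 14–16).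
- Equal: regiochemistry on ring A is unambiguous in both plans, because 24 has a symmetric ring A.
- Against: the step creates none of the four oxane stereocentres. C4 would have to be bonded to the α-carbon of a β-keto ester with no directing element comparable to step 13. The polycarbonyl chain with a Michael acceptor can close by aldol, pyrone or intramolecular Michael pathways, and its base meets a 2′-phenoxide chalcone.
- Step economy: clearly worse, because of the long linear assembly of the chain on a finished oxane.

Alternative 3: The cut is C5–C6 and O1–C6. In the forward sense a rhodium-catalysed hydroformylation of an acyclic 1,1-disubstituted alkene (C4=C5), steered by an ortho-diphenylphosphinobenzoate on the C3 oxygen, puts H on C4 and the formyl carbon on C5. The C2 hydroxyl then closes to lactol A3.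
- In its favour: ring A is attached before the ring exists, so there is no hindered vinyl coupling. C3 needs no inversion, CO supplies C6, and the directing group doubles as protection. On C3/C4 it is better than steps 9–11 of the chosen plan.
- Equal: the stereo-determining event is a substrate-bound metal hydride delivering H to C4, as in step 13. A3 still needs the anomeric activation, alkynylation and alkyne reduction of steps 7, 8 and 12.
- Against: the precursor is a differentiated syn-diol (free benzylic C2 hydroxyl, esterified C3 hydroxyl, acyl migration possible) that needs its own asymmetric synthesis. The alkene is an α-aryl styrene with two ortho substituents, so insertion should be slow. Selectivity of this directing group is established for methallyl, not aryl-substituted, systems.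
- Step economy: comparable overall. The ring-first chosen plan offers more predictable cyclic stereocontrol.

Key step: step 6

Assumption: 3-bromofuran-2-carbaldehyde, N-methoxy-N-methylprop-2-enamide and (−)-MIB are treated as purchasable; (−)-MIB is assumed to deliver aryl to the Si face of the aldehyde as it does alkyl groups, and its enantiomer would be used if the sense proved opposite.

## Route

Step 1
Reactants: 1 4-bromophenol
Product: 2 (4-bromophenoxy)triisopropylsilane
Conditions: i-Pr3SiCl, imidazole, DMF, 23 °C
Reagents that add atoms: chlorotriisopropylsilane, CC(C)[Si](Cl)(C(C)C)C(C)C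
Why: Standard silylation of a phenol; the bulky aryl silyl ether tolerates n-BuLi, mild Lewis acid, K2CO3/MeOH and hydrogenation, does not direct ortho-lithiation, and leaves at the end with buffered fluoride.

Step 2
Reactants: 2 (4-bromophenoxy)triisopropylsilane; 3 ethynyltrimethylsilane
Product: 4 trimethyl{[4-(triisopropylsilyloxy)phenyl]ethynyl}silane
Conditions: PdCl2(PPh3)2 (3 mol%), CuI (6 mol%), Et3N, 80 °C, sealed vessel
Reagents that add atoms: none
Why: Sonogashira coupling of an aryl bromide with a terminal alkyne; the C-silyl group is kept because the alkynylsilane itself is the nucleophile of step 8.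

Step 3
Reactants: 2 (4-bromophenoxy)triisopropylsilane; 5 N-methoxy-N-methylprop-2-enamide
Product: 6 (2E)-N-methoxy-N-methyl-3-[4-(triisopropylsilyloxy)phenyl]prop-2-enamide
Conditions: Pd(OAc)2 (3 mol%), P(o-tol)3 (6 mol%), Et3N, DMF, 100 °C
Reagents that add atoms: none
Why: Mizoroki–Heck arylation of an acrylamide; syn insertion and syn β-hydride elimination give the E alkene that becomes the chalcone double bond.

Step 4
Reactants: 7 5-methoxybenzene-1,3-diol
Product: 8 1-methoxy-3,5-bis(methoxymethoxy)benzene
Conditions: MeOCH2Cl, i-Pr2NEt, CH2Cl2, 0 → 23 °C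
Reagents that add atoms: chloromethyl methyl ether, COCCl
Why: O-Alkylation of both phenols; the two acetal ethers direct lithiation first to the carbon between them (step 11) and later to a carbon next to the methoxy group (step 14).

Step 5
Reactants: 2 (4-bromophenoxy)triisopropylsilane; 9 3-bromofuran-2-carbaldehyde
Product: 12 (S)-(3-bromofuran-2-yl)[4-(triisopropylsilyloxy)phenyl]methanol, via aryllithium 10 (not isolated), via arylbutylzinc 11 (not isolated)
Conditions: 2 (2 equiv.), n-BuLi, t-BuOMe, −78 °C; ZnCl2; n-BuLi; Et2NCH2CH2NEt2; (−)-MIB (10 mol%), toluene; 9, 0 °C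
Reagents that add atoms: none
Why: Bromine–lithium exchange and transmetalation give a mixed arylbutylzinc that transfers only its aryl group to the aldehyde under amino-alkoxide catalysis (catalytic enantioselective aryl transfer), while the diamine ties up LiCl and suppresses the racemic background. Through the same bicyclic transition state as in alkyl transfer with this ligand, the aryl group is expected on the Si face, which gives the S carbinol.

Step 6
Reactants: 12 (S)-(3-bromofuran-2-yl)[4-(triisopropylsilyloxy)phenyl]methanol
Product: 14 (2S)-4-bromo-6-hydroxy-2-[4-(triisopropylsilyloxy)phenyl]-2H-pyran-3(6H)-one (anomeric mixture; 2S,6R anomer drawn), via cis-enedione 13 (not isolated)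
Conditions: NBS (1.05 equiv.), NaHCO3, NaOAc, THF–H2O 4:1, 0 °C
Reagents that add atoms: water, O
Why: Achmatowicz rearrangement: NBS delivers electrophilic bromine to C5 of the furan, water adds at C2, and the 2,5-dihydrofuran collapses with loss of bromide to the cis-enedione 13, whose aldehyde carbon is the former furan C5. The carbinol oxygen adds to that aldehyde in a 6-exo-trig hemiacetalisation, which forms the O1–C6 bond and closes the only new ring, the six-membered pyranone. The closest known reaction type is the oxidative ring expansion of 2-furylcarbinols, aryl-substituted and 3-halogenated ones included, with buffered NBS or a peracid. No bond to the carbinol carbon is touched, so it becomes C2 with unchanged S configuration; C6 forms as an equilibrating anomeric centre that is erased in step 8, so no lasting stereocentre is created. The step needs selectivity for the furan over the silyloxyarene, which the far higher nucleophilicity of the furan α-position, one equivalent of oxidant and 0 °C should secure. It also needs the doubly activated carbinol not to ionise, which the NaHCO3/NaOAc buffer secures by removing HBr. The bromine on furan C3 is a spectator and emerges on C4 as the α-bromoenone, the handle for ring A.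

Step 7
Reactants: 14 (2S)-4-bromo-6-hydroxy-2-[4-(triisopropylsilyloxy)phenyl]-2H-pyran-3(6H)-one
Product: 15 (2S,6S)-6-acetoxy-4-bromo-2-[4-(triisopropylsilyloxy)phenyl]-2H-pyran-3(6H)-one (trans anomer drawn; both anomers usable)
Conditions: Ac2O, pyridine, CH2Cl2, 0 °C
Reagents that add atoms: acetic anhydride, CC(=O)OC(C)=O
Why: O-Acylation of the hemiacetal installs an anomeric leaving group; exposure to pyridine is kept cold and short because C2–H is benzylic and α to the ketone, and both anomers give the same cation in step 8.

Step 8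
Reactants: 15 (2S,6S)-6-acetoxy-4-bromo-2-[4-(triisopropylsilyloxy)phenyl]-2H-pyran-3(6H)-one; 4 trimethyl{[4-(triisopropylsilyloxy)phenyl]ethynyl}silane
Product: 16 (2S,6R)-4-bromo-2-[4-(triisopropylsilyloxy)phenyl]-6-{[4-(triisopropylsilyloxy)phenyl]ethynyl}-2H-pyran-3(6H)-one
Conditions: Me3SiOTf (0.2 equiv.), CH2Cl2, −78 → −40 °C
Reagents that add atoms: none
Why: The silyl triflate ionises the anomeric acetate to a ring oxocarbenium ion, which the alkynylsilane attacks at its silicon-bearing carbon (β-silyl, aryl-stabilised vinyl cation) before losing Me3Si+ to regenerate the promoter; this is a Lewis acid C-glycosylation of the kind used with glycal and pyranone acetates. Attack is axial and anti to the pseudo-equatorial C2 aryl, so C6 is formed trans to C2 (6R).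

Step 9
Reactants: 16 (2S,6R)-4-bromo-2-[4-(triisopropylsilyloxy)phenyl]-6-{[4-(triisopropylsilyloxy)phenyl]ethynyl}-2H-pyran-3(6H)-one
Product: 17 (2S,3S,6R)-4-bromo-2-[4-(triisopropylsilyloxy)phenyl]-6-{[4-(triisopropylsilyloxy)phenyl]ethynyl}-3,6-dihydro-2H-pyran-3-ol
Conditions: NaBH4, CeCl3·7H2O, MeOH–CH2Cl2, −78 °C
Reagents that add atoms: none
Why: Luche reduction gives clean 1,2-reduction of the α-bromoenone; hydride adds axially, anti to the axial C2–H of the half-chair with the C2 aryl pseudo-equatorial, so the hydroxyl is expected trans to the aryl (3S), as is general for 2,6-trans dihydropyranones. From here on C2 is no longer α to a carbonyl group.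

Step 10
Reactants: 17 (2S,3S,6R)-4-bromo-2-[4-(triisopropylsilyloxy)phenyl]-6-{[4-(triisopropylsilyloxy)phenyl]ethynyl}-3,6-dihydro-2H-pyran-3-ol
Product: 19 (2S,3R,6R)-4-bromo-2-[4-(triisopropylsilyloxy)phenyl]-6-{[4-(triisopropylsilyloxy)phenyl]ethynyl}-3,6-dihydro-2H-pyran-3-ol, via 4-nitrobenzoate 18 (not isolated)
Conditions: 4-O2NC6H4CO2H, PPh3, DIAD, THF, 0 → 23 °C; then MeOH, K2CO3, 0 °C
Reagents that add atoms: 4-nitrobenzoic acid, O=C(O)c1ccc(cc1)[N+](=O)[O-]
Why: Mitsunobu reaction: the carboxylate displaces the oxyphosphonium of the allylic alcohol with inversion to give the cis ester 18, and mild methanolysis, which aryl triisopropylsilyl ethers tolerate, frees the alcohol (its oxygen now comes from the acid). The hydroxyl is thereby placed on the face of the C2 aryl (3R), as the target and step 13 require.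

Step 11
Reactants: 19 (2S,3R,6R)-4-bromo-2-[4-(triisopropylsilyloxy)phenyl]-6-{[4-(triisopropylsilyloxy)phenyl]ethynyl}-3,6-dihydro-2H-pyran-3-ol; 8 1-methoxy-3,5-bis(methoxymethoxy)benzene
Product: 22 (2S,3S,6R)-4-[4-methoxy-2,6-bis(methoxymethoxy)phenyl]-2-[4-(triisopropylsilyloxy)phenyl]-6-{[4-(triisopropylsilyloxy)phenyl]ethynyl}-3,6-dihydro-2H-pyran-3-ol, via ring A aryllithium 20 (not isolated), via ring A arylzinc chloride 21 (not isolated)
Conditions: 8 (3 equiv.), n-BuLi, THF, 0 °C; ZnCl2, 0 → 23 °C; 19, Pd(OAc)2 (5 mol%), SPhos (10 mol%), THF, 50 °C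
Reagents that add atoms: none
Why: Directed ortho-lithiation of 8 between its two acetal ethers, transmetalation to zinc and Negishi coupling with the vinyl bromide; dialkylbiarylphosphine–palladium catalysts couple di-ortho-substituted arylzinc reagents and tolerate a free hydroxyl. The zinc reagent needs no base and cannot protodeboronate as the analogous 2,6-dialkoxyarylboronic acid would. No stereocentre is touched; the C3 descriptor changes to S only because ring A replaces bromine.

Step 12
Reactants: 22 (2S,3S,6R)-4-[4-methoxy-2,6-bis(methoxymethoxy)phenyl]-2-[4-(triisopropylsilyloxy)phenyl]-6-{[4-(triisopropylsilyloxy)phenyl]ethynyl}-3,6-dihydro-2H-pyran-3-ol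
Product: 23 (2S,3S,6S)-4-[4-methoxy-2,6-bis(methoxymethoxy)phenyl]-2-[4-(triisopropylsilyloxy)phenyl]-6-{2-[4-(triisopropylsilyloxy)phenyl]ethyl}-3,6-dihydro-2H-pyran-3-ol
Conditions: H2 (1 atm), RhCl(PPh3)3 (10 mol%), toluene–EtOH 1:1, 23 °C
Reagents that add atoms: none
Why: Homogeneous hydrogenation with RhCl(PPh3)3 saturates the disubstituted alkyne through the cis-alkene, is very slow with the hindered trisubstituted ring alkene and does not hydrogenolyse benzylic or allylic C–O bonds. The alkyne is removed here because it could inhibit the cationic catalyst of step 13.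

Step 13
Reactants: 23 (2S,3S,6S)-4-[4-methoxy-2,6-bis(methoxymethoxy)phenyl]-2-[4-(triisopropylsilyloxy)phenyl]-6-{2-[4-(triisopropylsilyloxy)phenyl]ethyl}-3,6-dihydro-2H-pyran-3-ol
Product: 24 (2S,3S,4S,6S)-4-[4-methoxy-2,6-bis(methoxymethoxy)phenyl]-2-[4-(triisopropylsilyloxy)phenyl]-6-{2-[4-(triisopropylsilyloxy)phenyl]ethyl}oxan-3-ol
Conditions: H2 (1 atm), [Ir(cod)(PCy3)(py)]PF6 (10 mol%), CH2Cl2, 23 °C
Reagents that add atoms: none
Why: Hydroxyl-directed hydrogenation: the cationic iridium centre binds the C3 hydroxyl and delivers both hydrogens to the alkene face that carries it, so H enters C4 cis to OH and ring A ends up trans to the hydroxyl and cis to the C6 chain (4S). This is established behaviour for cyclic allylic alcohols with this catalyst, trisubstituted alkenes included.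

Step 14
Reactants: 24 (2S,3S,4S,6S)-4-[4-methoxy-2,6-bis(methoxymethoxy)phenyl]-2-[4-(triisopropylsilyloxy)phenyl]-6-{2-[4-(triisopropylsilyloxy)phenyl]ethyl}oxan-3-ol; 6 (2E)-N-methoxy-N-methyl-3-[4-(triisopropylsilyloxy)phenyl]prop-2-enamide
Product: 26 (2E)-1-{3-[(2S,3S,4S,6S)-3-hydroxy-2-[4-(triisopropylsilyloxy)phenyl]-6-{2-[4-(triisopropylsilyloxy)phenyl]ethyl}oxan-4-yl]-6-methoxy-2,4-bis(methoxymethoxy)phenyl}-3-[4-(triisopropylsilyloxy)phenyl]prop-2-en-1-one, via dilithio species 25 (not isolated)
Conditions: n-BuLi (2.3 equiv.), THF, 0 °C; 6 (1.5 equiv.), −78 → 0 °C; aq. NH4Cl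
Reagents that add atoms: none
Why: The first equivalent of base forms the C3 alkoxide and the second lithiates ring A at the carbon flanked by an acetal ether and the methoxy group (directed ortho-metalation; the two candidate carbons are equivalent and the silyl ethers do not direct). The aryllithium adds to the N-methoxy-N-methylamide (Weinreb ketone synthesis) and the chelated tetrahedral intermediate releases the E enone only on work-up, so the chalcone is installed in one operation without Lewis acid.

Step 15
Reactants: 26 (2E)-1-{3-[(2S,3S,4S,6S)-3-hydroxy-2-[4-(triisopropylsilyloxy)phenyl]-6-{2-[4-(triisopropylsilyloxy)phenyl]ethyl}oxan-4-yl]-6-methoxy-2,4-bis(methoxymethoxy)phenyl}-3-[4-(triisopropylsilyloxy)phenyl]prop-2-en-1-one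
Product: 28 (2E)-1-{2,4-dihydroxy-3-[(2S,3S,4S,6S)-3-hydroxy-2-[4-(triisopropylsilyloxy)phenyl]-6-{2-[4-(triisopropylsilyloxy)phenyl]ethyl}oxan-4-yl]-6-methoxyphenyl}-3-[4-(triisopropylsilyloxy)phenyl]prop-2-en-1-one, via tris(trimethylsilyl) ether 27 (not isolated)
Conditions: Me3SiOTf (6 equiv.), 2,2′-bipyridyl (9 equiv.), CH2Cl2, 0 → 23 °C; then H2O
Reagents that add atoms: none
Why: A silyl triflate buffered by 2,2′-bipyridyl converts aryl methoxymethyl ethers into aryl trimethylsilyl ethers under non-protic conditions, and water then hydrolyses them together with the transient C3 silyl ether. No acid strong enough to ionise the C2–O1 benzylic ether or to cyclise the chalcone is present, and the bulky aryl silyl ethers are untouched.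

Step 16
Reactants: 28 (2E)-1-{2,4-dihydroxy-3-[(2S,3S,4S,6S)-3-hydroxy-2-[4-(triisopropylsilyloxy)phenyl]-6-{2-[4-(triisopropylsilyloxy)phenyl]ethyl}oxan-4-yl]-6-methoxyphenyl}-3-[4-(triisopropylsilyloxy)phenyl]prop-2-en-1-one
Product: 29 (2E)-1-{2,4-dihydroxy-3-[(2S,3S,4S,6S)-3-hydroxy-2-(4-hydroxyphenyl)-6-[2-(4-hydroxyphenyl)ethyl]oxan-4-yl]-6-methoxyphenyl}-3-(4-hydroxyphenyl)prop-2-en-1-one
Conditions: Bu4NF, AcOH (1:1, 4 equiv.), THF, 0 °C
Reagents that add atoms: none
Why: Fluoride cleaves the three aryl O–Si bonds; acetic acid keeps the phenols protonated so the 2′-hydroxychalcone is not held as a phenoxide (flavanone closure), and the 4-hydroxybenzyl ether at C2 never meets acid.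

## Compound list

1 | 4-bromophenol | Oc1ccc(Br)cc1 | starting material
2 | (4-bromophenoxy)triisopropylsilane | CC(C)[Si](Oc1ccc(Br)cc1)(C(C)C)C(C)C | intermediate
3 | ethynyltrimethylsilane | C#C[Si](C)(C)C | starting material
4 | trimethyl{[4-(triisopropylsilyloxy)phenyl]ethynyl}silane | C[Si](C)(C)C#Cc1ccc(O[Si](C(C)C)(C(C)C)C(C)C)cc1 | intermediate
5 | N-methoxy-N-methylprop-2-enamide | C=CC(=O)N(C)OC | starting material
6 | (2E)-N-methoxy-N-methyl-3-[4-(triisopropylsilyloxy)phenyl]prop-2-enamide | CON(C)C(=O)/C=C/c1ccc(O[Si](C(C)C)(C(C)C)C(C)C)cc1 | intermediate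
7 | 5-methoxybenzene-1,3-diol | COc1cc(O)cc(O)c1 | starting material
8 | 1-methoxy-3,5-bis(methoxymethoxy)benzene | COCOc1cc(OC)cc(OCOC)c1 | intermediate
9 | 3-bromofuran-2-carbaldehyde | O=Cc1occc1Br | starting material
10 | [4-(triisopropylsilyloxy)phenyl]lithium | [Li]c1ccc(O[Si](C(C)C)(C(C)C)C(C)C)cc1 | intermediate
11 | butyl[4-(triisopropylsilyloxy)phenyl]zinc | CCCC[Zn]c1ccc(O[Si](C(C)C)(C(C)C)C(C)C)cc1 | intermediate
12 | (S)-(3-bromofuran-2-yl)[4-(triisopropylsilyloxy)phenyl]methanol | O[C@@H](c1ccc(O[Si](C(C)C)(C(C)C)C(C)C)cc1)c1occc1Br | intermediate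
13 | (2E,5S)-3-bromo-5-hydroxy-4-oxo-5-[4-(triisopropylsilyloxy)phenyl]pent-2-enal (cis-enedione: the two carbonyl carbons are cis on the C=C) | O=C/C=C(Br)\C(=O)[C@@H](O)c1ccc(O[Si](C(C)C)(C(C)C)C(C)C)cc1 | intermediate
14 | (2S)-4-bromo-6-hydroxy-2-[4-(triisopropylsilyloxy)phenyl]-2H-pyran-3(6H)-one (2S,6R anomer drawn) | O=C1C(Br)=C[C@H](O)O[C@H]1c1ccc(O[Si](C(C)C)(C(C)C)C(C)C)cc1 | intermediate
15 | (2S,6S)-6-acetoxy-4-bromo-2-[4-(triisopropylsilyloxy)phenyl]-2H-pyran-3(6H)-one | O=C1C(Br)=C[C@H](OC(C)=O)O[C@H]1c1ccc(O[Si](C(C)C)(C(C)C)C(C)C)cc1 | intermediate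
16 | (2S,6R)-4-bromo-2-[4-(triisopropylsilyloxy)phenyl]-6-{[4-(triisopropylsilyloxy)phenyl]ethynyl}-2H-pyran-3(6H)-one | O=C1C(Br)=C[C@H](C#Cc2ccc(O[Si](C(C)C)(C(C)C)C(C)C)cc2)O[C@H]1c1ccc(O[Si](C(C)C)(C(C)C)C(C)C)cc1 | intermediate
17 | (2S,3S,6R)-4-bromo-2-[4-(triisopropylsilyloxy)phenyl]-6-{[4-(triisopropylsilyloxy)phenyl]ethynyl}-3,6-dihydro-2H-pyran-3-ol | O[C@@H]1C(Br)=C[C@H](C#Cc2ccc(O[Si](C(C)C)(C(C)C)C(C)C)cc2)O[C@H]1c1ccc(O[Si](C(C)C)(C(C)C)C(C)C)cc1 | intermediate
18 | (2S,3R,6R)-4-bromo-2-[4-(triisopropylsilyloxy)phenyl]-6-{[4-(triisopropylsilyloxy)phenyl]ethynyl}-3,6-dihydro-2H-pyran-3-yl 4-nitrobenzoate | O=C(O[C@H]1C(Br)=C[C@H](C#Cc2ccc(O[Si](C(C)C)(C(C)C)C(C)C)cc2)O[C@H]1c1ccc(O[Si](C(C)C)(C(C)C)C(C)C)cc1)c1ccc(cc1)[N+](=O)[O-] | intermediate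
19 | (2S,3R,6R)-4-bromo-2-[4-(triisopropylsilyloxy)phenyl]-6-{[4-(triisopropylsilyloxy)phenyl]ethynyl}-3,6-dihydro-2H-pyran-3-ol | O[C@H]1C(Br)=C[C@H](C#Cc2ccc(O[Si](C(C)C)(C(C)C)C(C)C)cc2)O[C@H]1c1ccc(O[Si](C(C)C)(C(C)C)C(C)C)cc1 | intermediate
20 | [4-methoxy-2,6-bis(methoxymethoxy)phenyl]lithium | [Li]c1c(OCOC)cc(OC)cc1OCOC | intermediate
21 | chloro[4-methoxy-2,6-bis(methoxymethoxy)phenyl]zinc | Cl[Zn]c1c(OCOC)cc(OC)cc1OCOC | intermediate
22 | (2S,3S,6R)-4-[4-methoxy-2,6-bis(methoxymethoxy)phenyl]-2-[4-(triisopropylsilyloxy)phenyl]-6-{[4-(triisopropylsilyloxy)phenyl]ethynyl}-3,6-dihydro-2H-pyran-3-ol | O[C@H]1C(c2c(OCOC)cc(OC)cc2OCOC)=C[C@H](C#Cc2ccc(O[Si](C(C)C)(C(C)C)C(C)C)cc2)O[C@H]1c1ccc(O[Si](C(C)C)(C(C)C)C(C)C)cc1 | intermediate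
23 | (2S,3S,6S)-4-[4-methoxy-2,6-bis(methoxymethoxy)phenyl]-2-[4-(triisopropylsilyloxy)phenyl]-6-{2-[4-(triisopropylsilyloxy)phenyl]ethyl}-3,6-dihydro-2H-pyran-3-ol | O[C@H]1C(c2c(OCOC)cc(OC)cc2OCOC)=C[C@H](CCc2ccc(O[Si](C(C)C)(C(C)C)C(C)C)cc2)O[C@H]1c1ccc(O[Si](C(C)C)(C(C)C)C(C)C)cc1 | intermediate
24 | (2S,3S,4S,6S)-4-[4-methoxy-2,6-bis(methoxymethoxy)phenyl]-2-[4-(triisopropylsilyloxy)phenyl]-6-{2-[4-(triisopropylsilyloxy)phenyl]ethyl}oxan-3-ol | COc1cc(OCOC)c([C@@H]2C[C@H](CCc3ccc(O[Si](C(C)C)(C(C)C)C(C)C)cc3)O[C@@H](c3ccc(O[Si](C(C)C)(C(C)C)C(C)C)cc3)[C@H]2O)c(OCOC)c1 | intermediate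
25 | O3,C3′-dilithio derivative of 24 (lithium alkoxide at C3; ring A lithiated between an acetal ether and the methoxy group) | COc1cc(OCOC)c([C@@H]2C[C@H](CCc3ccc(O[Si](C(C)C)(C(C)C)C(C)C)cc3)O[C@@H](c3ccc(O[Si](C(C)C)(C(C)C)C(C)C)cc3)[C@H]2O[Li])c(OCOC)c1[Li] | intermediate
26 | (2E)-1-{3-[(2S,3S,4S,6S)-3-hydroxy-2-[4-(triisopropylsilyloxy)phenyl]-6-{2-[4-(triisopropylsilyloxy)phenyl]ethyl}oxan-4-yl]-6-methoxy-2,4-bis(methoxymethoxy)phenyl}-3-[4-(triisopropylsilyloxy)phenyl]prop-2-en-1-one | COc1cc(OCOC)c([C@@H]2C[C@H](CCc3ccc(O[Si](C(C)C)(C(C)C)C(C)C)cc3)O[C@@H](c3ccc(O[Si](C(C)C)(C(C)C)C(C)C)cc3)[C@H]2O)c(OCOC)c1C(=O)/C=C/c1ccc(O[Si](C(C)C)(C(C)C)C(C)C)cc1 | intermediate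
27 | tris(trimethylsilyl) ether of 28 (trimethylsilyl on O2′, O4′ and the C3 oxygen) | COc1cc(O[Si](C)(C)C)c([C@@H]2C[C@H](CCc3ccc(O[Si](C(C)C)(C(C)C)C(C)C)cc3)O[C@@H](c3ccc(O[Si](C(C)C)(C(C)C)C(C)C)cc3)[C@H]2O[Si](C)(C)C)c(O[Si](C)(C)C)c1C(=O)/C=C/c1ccc(O[Si](C(C)C)(C(C)C)C(C)C)cc1 | intermediate
28 | (2E)-1-{2,4-dihydroxy-3-[(2S,3S,4S,6S)-3-hydroxy-2-[4-(triisopropylsilyloxy)phenyl]-6-{2-[4-(triisopropylsilyloxy)phenyl]ethyl}oxan-4-yl]-6-methoxyphenyl}-3-[4-(triisopropylsilyloxy)phenyl]prop-2-en-1-one | COc1cc(O)c([C@@H]2C[C@H](CCc3ccc(O[Si](C(C)C)(C(C)C)C(C)C)cc3)O[C@@H](c3ccc(O[Si](C(C)C)(C(C)C)C(C)C)cc3)[C@H]2O)c(O)c1C(=O)/C=C/c1ccc(O[Si](C(C)C)(C(C)C)C(C)C)cc1 | intermediate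
29 | (2E)-1-{2,4-dihydroxy-3-[(2S,3S,4S,6S)-3-hydroxy-2-(4-hydroxyphenyl)-6-[2-(4-hydroxyphenyl)ethyl]oxan-4-yl]-6-methoxyphenyl}-3-(4-hydroxyphenyl)prop-2-en-1-one | COc1cc(O)c([C@@H]2C[C@H](CCc3ccc(O)cc3)O[C@@H](c3ccc(O)cc3)[C@H]2O)c(O)c1C(=O)/C=C/c1ccc(O)cc1 | target

## Step count and least certain steps

Total: 16 steps. Longest linear sequence: 13 steps (1, 5, 6, 7, 8, 9, 10, 11, 12, 13, 14, 15, 16).

Step 6 (key step). The most likely failures are competing electrophilic bromination of the silyloxyarene, acid-promoted ionisation of the doubly activated carbinol (loss of enantiopurity, ether formation) if HBr is not scavenged fast enough, or slow oxidation of the bromine-deactivated furan with over-oxidation. The fallback sets out from 12 and returns at 14. It uses dye-sensitised photooxygenation (O2, rose bengal, visible light, CH2Cl2–MeOH, −78 °C), in which singlet oxygen adds across furan C2/C5 in a [4+2] sense to give the furan endoperoxide F1. Reduction with Me2S gives the same enedione 13, which closes to 14. No electrophilic halogen and no acid are involved.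

Step 5. Facial selectivity may be eroded by an uncatalysed, LiCl-promoted background addition or by the ortho bromine of the aldehyde in the catalyst pocket, and the sense of induction is taken by analogy. The fallback sets out from 2 and 9 and returns at 12. Magnesium in THF converts 2 into the aryl Grignard reagent F2, which adds to 9 to give the racemic carbinol F3. MnO2 oxidises F3 to the ketone F4. Asymmetric transfer hydrogenation of F4 with RuCl(p-cymene)[TsDPEN] (the enantiomer that delivers the S carbinol) in HCO2H–Et3N then gives 12. Which ligand enantiomer gives S depends on whether the in-plane para-substituted phenyl ring takes the place of the phenyl of acetophenone and the twisted bromofuryl ring that of its methyl group.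

Step 8. The alkynylsilane may be too weak a nucleophile, so that the α-keto oxocarbenium ion decomposes before capture, or the propargylic C6–O1 bond may re-ionise and erode the trans selectivity. The fallback sets out from 4 and 15 and returns at 16. K2CO3 in MeOH removes the C-silyl group of 4 to give the terminal alkyne F5. n-BuLi converts F5 into the lithium acetylide F6, and BF3·OEt2 at −78 °C converts that into the lithium alkynyltrifluoroborate F7. F7 is a far stronger alkynyl donor and captures the cation generated from 15 by the excess BF3·OEt2 in the same flask to give 16.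

Step 10. Displacement at the hindered allylic C3 may be outrun by elimination, by SN2′ attack at C5, or by a retentive acyloxyphosphonium pathway. The fallback sets out from 16 and returns at 19, bypassing 17 and 18. It is a reagent-controlled Corey–Bakshi–Shibata reduction with (S)-2-methyl-CBS-oxazaborolidine (20 mol%) and catecholborane in toluene at −78 °C. With the bromovinyl carbon as the large group, as in 2-bromocycloalkenones, the S catalyst is expected to deliver the 3R alcohol directly. It makes no compound outside the list.

Step 11. Transmetalation and reductive elimination at the doubly ortho-substituted arylzinc may be slow, so that reduction of the C–Br bond or quenching of the zinc reagent by the free hydroxyl competes. The fallback sets out from 19 and 20 and returns at 22. Quenching 20 with B(OMe)3 followed by mild aqueous acid gives the ring A boronic acid F8. F8 is coupled with 19 in a Suzuki–Miyaura reaction (Pd(OAc)2, SPhos, K3PO4, toluene–H2O, 60 °C), in which the boronate pathway is activated by base and a large excess of F8 can offset protodeboronation.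

Step 14. Lithiation may be unselective (ortho to a silyl ether, or at the benzylic C2–H with ring opening by β-elimination) or incomplete because the lithium alkoxide aggregates. The fallback sets out from 24 and returns at 26. NBS in MeCN at −20 °C brominates only the trialkoxy ring A to give the aryl bromide F9. n-BuLi (1 equiv.) then t-BuLi (2 equiv.) at −78 °C gives 25 by deprotonation of the hydroxyl and bromine–lithium exchange at a defined position, and addition of 6 gives 26.

## Further compounds

F1 | step 6 | (S)-(6-bromo-2,3,7-trioxabicyclo[2.2.1]hept-5-en-1-yl)[4-(triisopropylsilyloxy)phenyl]methanol (furan endoperoxide; bridgehead configuration not defined) | O[C@@H](c1ccc(O[Si](C(C)C)(C(C)C)C(C)C)cc1)C12OOC(C=C1Br)O2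
F2 | step 5 | bromo[4-(triisopropylsilyloxy)phenyl]magnesium | Br[Mg]c1ccc(O[Si](C(C)C)(C(C)C)C(C)C)cc1
F3 | step 5 | racemic (3-bromofuran-2-yl)[4-(triisopropylsilyloxy)phenyl]methanol | OC(c1ccc(O[Si](C(C)C)(C(C)C)C(C)C)cc1)c1occc1Br
F4 | step 5 | (3-bromofuran-2-yl)[4-(triisopropylsilyloxy)phenyl]methanone | O=C(c1ccc(O[Si](C(C)C)(C(C)C)C(C)C)cc1)c1occc1Br
F5 | step 8 | (4-ethynylphenoxy)triisopropylsilane | C#Cc1ccc(O[Si](C(C)C)(C(C)C)C(C)C)cc1
F6 | step 8 | {[4-(triisopropylsilyloxy)phenyl]ethynyl}lithium | [Li]C#Cc1ccc(O[Si](C(C)C)(C(C)C)C(C)C)cc1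
F7 | step 8 | lithium trifluoro{[4-(triisopropylsilyloxy)phenyl]ethynyl}borate | [Li+].F[B-](F)(F)C#Cc1ccc(O[Si](C(C)C)(C(C)C)C(C)C)cc1
F0 | step 10 | none | none
F8 | step 11 | [4-methoxy-2,6-bis(methoxymethoxy)phenyl]boronic acid | COCOc1cc(OC)cc(OCOC)c1B(O)O
F9 | step 14 | (2S,3S,4S,6S)-4-[3-bromo-4-methoxy-2,6-bis(methoxymethoxy)phenyl]-2-[4-(triisopropylsilyloxy)phenyl]-6-{2-[4-(triisopropylsilyloxy)phenyl]ethyl}oxan-3-ol | COc1cc(OCOC)c([C@@H]2C[C@H](CCc3ccc(O[Si](C(C)C)(C(C)C)C(C)C)cc3)O[C@@H](c3ccc(O[Si](C(C)C)(C(C)C)C(C)C)cc3)[C@H]2O)c(OCOC)c1Br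
A1 | alternative 1 | (2S)-5-{[tert-butyl(dimethyl)silyl]oxy}-2-{2-[4-(methoxymethoxy)phenyl]ethyl}-2,3-dihydro-4H-pyran-4-one (target numbering: 6S, silyloxy on C3, 5,6-dihydro) | O=C1C[C@H](CCc2ccc(OCOC)cc2)OC=C1O[Si](C)(C)C(C)(C)C
A2 | alternative 2 | (2E)-1-{3-[(2S,3S,4S,6S)-3-{[tert-butyl(dimethyl)silyl]oxy}-2-[4-(methoxymethoxy)phenyl]-6-{2-[4-(methoxymethoxy)phenyl]ethyl}oxan-4-yl]-2,4-dihydroxy-6-methoxyphenyl}-3-[4-(methoxymethoxy)phenyl]prop-2-en-1-one | COc1cc(O)c([C@@H]2C[C@H](CCc3ccc(OCOC)cc3)O[C@@H](c3ccc(OCOC)cc3)[C@H]2O[Si](C)(C)C(C)(C)C)c(O)c1C(=O)/C=C/c1ccc(OCOC)cc1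
A3 | alternative 3 | (2S,3S,4S,6R)-6-hydroxy-4-[4-methoxy-2,6-bis(methoxymethoxy)phenyl]-2-[4-(methoxymethoxy)phenyl]oxan-3-yl 2-(diphenylphosphanyl)benzoate (one anomer drawn) | O[C@H]1C[C@@H](c2c(OCOC)cc(OC)cc2OCOC)[C@H](OC(=O)c2ccccc2P(c2ccccc2)c2ccccc2)[C@H](c2ccc(OCOC)cc2)O1
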